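**Retrosynthetic overview**

1. Numbering used throughout: C1 (ring C=CH2), C2 (CHOH), C3 (CH2), C4 (ring-fusion CH), C5 (CMe2), C6 (CHBr), C7 and C8 (CH2), C9 (ring-fusion C(Me)–O), O10, C11 (O–CH), C12 (CH2Br).
2. Feature: in the oxepane ring (C9–O10–C11–C1–C2–C3–C4), C1 is a lone carbon wedged between the oxygen-bearing C11 and C2. It is excised as a dibromocarbene carbon, so the oxepane is traced back through a gem-dibromocyclopropane to the trans-fused dihydropyran enol ether O10–C11=C2–C3–C4–C9.
3. After the expansion: C11 ketal → C11–H (silane), C1–Br → C1–Me (Negishi), C12–OTIPS → C12–Br, then C1=C2 α-epoxide → exocyclic allylic alcohol (aluminium amide).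
4. Before the expansion: the enol ether comes from δ-lactone 6 (ketene acetal phosphate, Pd methoxycarbonylation, DIBAL, TIPS). Lactone 6 comes from (E)-geranylacetic acid by catalyst-controlled brominative polyene cyclization (sets C4, C6, C9); the acid comes from geranyl bromide and malonate.
5. Ring order: cyclohexane and pyranone rings together (step 3) → cyclopropane (step 8) → oxepene by expansion of the pyran ring (step 9).

Key step: step 9

Assumption: in step 3 the antipode of the BINOL-derived catalyst is the one that delivers the (6S)-bromide; which antipode does so has to be fixed by correlation, and the route is drawn for that enantiomer.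

**Route**

Step 1
Reactants: 1 geranyl bromide; 2 diethyl malonate
Product: 3 diethyl 2-[(2E)-3,7-dimethylocta-2,6-dien-1-yl]propanedioate
Conditions: NaH, THF, 0 °C → rt (2 in excess)
Reagents that add atoms: none
Why: Malonic ester alkylation, in which the sodium enolate displaces the primary allylic bromide by SN2 with the E-alkene untouched, excess malonate suppressing dialkylation; no stereocentre is formed.

Step 2
Reactants: 3 diethyl geranylmalonate
Product: 5 (4E)-5,9-dimethyldeca-4,8-dienoic acid (geranylacetic acid), via geranylmalonic acid 4 (not isolated)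
Conditions: KOH, EtOH/H2O, reflux; 1 M HCl, 0 °C; pyridine, 115 °C
Reagents that add atoms: potassium hydroxide, [K+].[OH-]
Why: Saponification followed by thermal decarboxylation of the malonic acid (malonic ester synthesis) should give the γ,δ-unsaturated acid, the cold dilute acidification being too mild to protonate the trisubstituted alkenes.

Step 3
Reactants: 5 geranylacetic acid
Product: 6 (4aS,6S,8aS)-6-bromo-5,5,8a-trimethyloctahydro-2H-chromen-2-one (trans-fused, Br equatorial)
Conditions: chiral BINOL-derived thiophosphoramide (10 mol %), DBDMH (0.55 equiv), PhMe/CH2Cl2, −78 °C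
Reagents that add atoms: 1,3-dibromo-5,5-dimethylhydantoin, CC1(C)N(Br)C(=O)N(Br)C1=O
Why: Enantioselective bromonium-induced polyene cyclization under chiral Lewis-base catalysis, in which Br+ goes to the terminal C5=C6 alkene, the (E)-C4=C9 alkene attacks through a chair transition state and the carboxyl oxygen traps the C9 cation, so that the E geometry sets the trans fusion (C4–H anti to C9–Me) and the equatorial bromide while the catalyst sets the absolute sense at C4, C6 and C9.

Step 4
Reactants: 6 bromo δ-lactone
Product: 7 (4aS,6S,8aS)-6-bromo-5,5,8a-trimethyl-4a,5,6,7,8,8a-hexahydro-4H-chromen-2-yl diphenyl phosphate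
Conditions: KHMDS, (PhO)2P(O)Cl, HMPA, THF, −78 °C
Reagents that add atoms: diphenyl chlorophosphate, O=P(Cl)(Oc1ccccc1)Oc1ccccc1
Why: Kinetic enolization of the lactone and O-phosphorylation of the potassium enolate (ketene acetal phosphate formation), the equatorial neopentyl-type C6–Br having no antiperiplanar hydrogen for E2 at −78 °C.

Step 5
Reactants: 7 ketene acetal phosphate
Product: 8 methyl (4aS,6S,8aS)-6-bromo-5,5,8a-trimethyl-4a,5,6,7,8,8a-hexahydro-4H-chromene-2-carboxylate
Conditions: Pd(PPh3)4 (cat.), CO (1 atm), MeOH, Et3N, DMF, 60 °C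
Reagents that add atoms: carbon monoxide, [C-]#[O+]; methanol, CO
Why: Palladium-catalysed alkoxycarbonylation of the ketene acetal phosphate (oxidative addition into C11–OP, CO insertion, methanolysis) should install C12, the unactivated secondary alkyl bromide being inert to Pd(0)/PPh3.

Step 6
Reactants: 8 enol ether ester
Product: 9 [(4aS,6S,8aS)-6-bromo-5,5,8a-trimethyl-4a,5,6,7,8,8a-hexahydro-4H-chromen-2-yl]methanol
Conditions: DIBAL-H (2.5 equiv), CH2Cl2, −78 °C; Rochelle salt
Reagents that add atoms: none
Why: DIBAL 1,2-reduction of the α-alkoxy acrylate to the allylic alcohol, which leaves the C–Br bond and the enol ether untouched, the non-acidic work-up protecting the acid-labile enol ether.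

Step 7
Reactants: 9 allylic alcohol
Product: 10 {[(4aS,6S,8aS)-6-bromo-5,5,8a-trimethyl-4a,5,6,7,8,8a-hexahydro-4H-chromen-2-yl]methoxy}tri(propan-2-yl)silane
Conditions: TIPSCl, imidazole, DMAP (cat.), DMF, rt
Reagents that add atoms: triisopropylsilyl chloride, CC(C)[Si](Cl)(C(C)C)C(C)C
Why: Imidazole-mediated silylation of the primary alcohol, the TIPS ether being chosen because it should survive alkoxide, hot carbonate/methanol and Lewis acid/silane in steps 8–10.

Step 8
Reactants: 10 silylated dihydropyran; 11 bromoform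
Product: 12 gem-dibromocyclopropane: C1Br2 bridging C11 and C2 on the α face of 10 (C2 R, C11 R), with C11 still carrying CH2OTIPS; used crude
Conditions: KOt-Bu, pentane, −20 → 0 °C
Reagents that add atoms: none
Why: α-Elimination of HBr from bromoform gives dibromocarbene, which adds stereospecifically ([2+1] cheletropic addition) to the electron-rich enol ether C11=C2 from the α face, anti to the axial C9 methyl that stands 1,3 to C11, thereby setting C11 and C2, both of which are erased or reset later.

Step 9
Reactants: 12 gem-dibromocyclopropane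
Product: 13 (2S,5aS,7S,9aS)-3,7-dibromo-2-methoxy-6,6,9a-trimethyl-2-{[(triisopropylsilyl)oxy]methyl}-2,5,5a,6,7,8,9,9a-octahydro-1-benzoxepine (C11 methyl ketal, C1(Br)=C2)
Conditions: K2CO3, MeOH/THF, 60 °C
Reagents that add atoms: methanol, CO
Why: The endo C1–Br bond (syn to the pyran ring) ionizes with concerted disrotatory electrocyclic cleavage of the C11–C2 bond (cyclopropyl-to-allyl cation opening), assisted by the O10 lone pair and driven by strain release, to a 2-bromoallyl/oxocarbenium cation that methanol captures at C11. The closest known reaction is the carbonate/methanol (or silver-promoted) expansion of glycal-derived gem-dibromocyclopropanes to 2-bromo-oxepene methyl glycosides; substrates with a carbon substituent on the oxygen-bearing carbon are less documented, but this substituent only adds stabilization to the cation. The seven-membered ring (C9, O10, C11, C1, C2, C3, C4) is formed not by a new ring bond but by ring expansion: the zero-atom bridge C11–C2 of the bicyclo[4.1.0] unit is cut, so that C1 becomes a ring member. The one new stereocentre, the C11 ketal, should arise by methanol attack on the α face, anti to the pseudoaxial C9 methyl, and its configuration is of no consequence because C11 is planarized again in step 10. The step needs regioselectivity (cleavage of the internal bond, capture at C11 and not at C2), which oxygen stabilization of the charge at C11 secures, and chemoselectivity over the C6 bromide, which its secondary neopentyl nature and the mild base secure. Carbonate scavenges HBr so that the ketal and the TIPS ether should survive.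

Step 10
Reactants: 13 bromo-oxepene methyl ketal
Product: 14 (2S,5aS,7S,9aS)-3,7-dibromo-6,6,9a-trimethyl-2-{[(triisopropylsilyl)oxy]methyl}-2,5,5a,6,7,8,9,9a-octahydro-1-benzoxepine (C11–H α)
Conditions: Et3SiH, TMSOTf (cat.), CH2Cl2, −78 → −40 °C
Reagents that add atoms: none
Why: Ionic hydrogenation of the ketal (Kishi-type reductive deoxygenation), in which the Lewis acid ionizes the methoxy group to the alkenyl oxocarbenium ion and the silane adds at C11 from the α face, anti to the pseudoaxial C9 methyl that stands 1,3 to C11 across O10, so that C11–H is α and CH2OTIPS is cis to the C9 methyl.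

Step 11
Reactants: 14 vinyl bromide
Product: 15 (2R,5aS,7S,9aS)-7-bromo-3,6,6,9a-tetramethyl-2-{[(triisopropylsilyl)oxy]methyl}-2,5,5a,6,7,8,9,9a-octahydro-1-benzoxepine
Conditions: MeZnCl, Pd(dppf)Cl2 (cat.), THF, 60 °C
Reagents that add atoms: methylzinc chloride, C[Zn]Cl
Why: Negishi coupling, in which Pd(0) inserts only into the C(sp2)–Br bond (the secondary neopentyl C6–Br does not add to Pd/dppf) and transmetalation/reductive elimination puts the methyl on C1 with the ring alkene retained.

Step 12
Reactants: 15 TIPS ether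
Product: 16 [(2R,5aS,7S,9aS)-7-bromo-3,6,6,9a-tetramethyl-2,5,5a,6,7,8,9,9a-octahydro-1-benzoxepin-2-yl]methanol
Conditions: TBAF, THF, 0 °C → rt
Reagents that add atoms: none
Why: Fluoride-induced desilylation, nothing else in the molecule being fluoride-labile under these conditions (the equatorial C6–Br lacks an antiperiplanar hydrogen for E2).

Step 13
Reactants: 16 primary alcohol
Product: 17 (2R,5aS,7S,9aS)-7-bromo-2-(bromomethyl)-3,6,6,9a-tetramethyl-2,5,5a,6,7,8,9,9a-octahydro-1-benzoxepine
Conditions: CBr4, PPh3, 2,6-lutidine, CH2Cl2, 0 °C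
Reagents that add atoms: carbon tetrabromide, BrC(Br)(Br)Br
Why: Appel reaction, in which bromide displaces the alkoxyphosphonium group at primary C12 by SN2 (as in C6 bromination of pyranosides) without touching a stereocentre.

Step 14
Reactants: 17 dibromide
Product: 18 (2R,3R,4R,5aS,7S,9aS)-7-bromo-2-(bromomethyl)-3,4-epoxy-3,6,6,9a-tetramethyldecahydro-1-benzoxepine (C1–C2 α-epoxide, oxygen anti to C12 and the C9 methyl)
Conditions: DMDO, acetone, 0 °C
Reagents that add atoms: dimethyldioxirane, CC1(C)OO1
Why: Electrophilic epoxidation of the only alkene, the trisubstituted C1=C2, under neutral conditions, expected from the α face because the pseudoaxial C11 CH2Br (held so by A(1,2) strain with the C1 methyl) and the C9 methyl crowd the β face; this sets C1 and C2, the C2–O bond being the target carbinol bond.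

Step 15
Reactants: 18 α-epoxide
Product: 19 (2R,4R,5aS,7S,9aS)-7-bromo-2-(bromomethyl)-6,6,9a-trimethyl-3-methylidenedecahydro-1-benzoxepin-4-ol (target)
Conditions: LiTMP, Et2AlCl (→ Et2AlTMP), PhMe, 0 °C
Reagents that add atoms: none
Why: Yamamoto epoxide-to-allylic-alcohol isomerization, in which aluminium binds the epoxide oxygen and the bulky amide removes, in a cyclic syn elimination, a proton from the least hindered β position (the C1 methyl), so that C1–O breaks, the exocyclic C1=CH2 forms and the C2–O bond keeps its α configuration, while the hindered non-nucleophilic base should spare both bromides.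

**Compound list**

1 | geranyl bromide, (2E)-1-bromo-3,7-dimethylocta-2,6-diene | CC(C)=CCC/C(C)=C/CBr | starting material
2 | diethyl malonate | CCOC(=O)CC(=O)OCC | starting material
3 | diethyl 2-[(2E)-3,7-dimethylocta-2,6-dien-1-yl]propanedioate | CC(C)=CCC/C(C)=C/CC(C(=O)OCC)C(=O)OCC | intermediate
4 | 2-[(2E)-3,7-dimethylocta-2,6-dien-1-yl]propanedioic acid (geranylmalonic acid, not isolated) | CC(C)=CCC/C(C)=C/CC(C(=O)O)C(=O)O | intermediate
5 | (4E)-5,9-dimethyldeca-4,8-dienoic acid | CC(C)=CCC/C(C)=C/CCC(=O)O | intermediate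
6 | (4aS,6S,8aS)-6-bromo-5,5,8a-trimethyloctahydro-2H-chromen-2-one | O=C1CC[C@H]2C(C)(C)[C@@H](Br)CC[C@]2(C)O1 | intermediate
7 | (4aS,6S,8aS)-6-bromo-5,5,8a-trimethyl-4a,5,6,7,8,8a-hexahydro-4H-chromen-2-yl diphenyl phosphate | O=P(Oc1ccccc1)(Oc1ccccc1)OC1=CC[C@H]2C(C)(C)[C@@H](Br)CC[C@]2(C)O1 | intermediate
8 | methyl (4aS,6S,8aS)-6-bromo-5,5,8a-trimethyl-4a,5,6,7,8,8a-hexahydro-4H-chromene-2-carboxylate | COC(=O)C1=CC[C@H]2C(C)(C)[C@@H](Br)CC[C@]2(C)O1 | intermediate
9 | [(4aS,6S,8aS)-6-bromo-5,5,8a-trimethyl-4a,5,6,7,8,8a-hexahydro-4H-chromen-2-yl]methanol | OCC1=CC[C@H]2C(C)(C)[C@@H](Br)CC[C@]2(C)O1 | intermediate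
10 | triisopropylsilyl ether of 9 | CC(C)[Si](C(C)C)(C(C)C)OCC1=CC[C@H]2C(C)(C)[C@@H](Br)CC[C@]2(C)O1 | intermediate
11 | bromoform | BrC(Br)Br | starting material
12 | gem-dibromocyclopropane fused at C11–C2 (α face; C2 R, C11 R) | BrC1(Br)[C@@H]2C[C@H]3C(C)(C)[C@@H](Br)CC[C@]3(C)O[C@]12CO[Si](C(C)C)(C(C)C)C(C)C | intermediate
13 | (2S,5aS,7S,9aS)-3,7-dibromo-2-methoxy-6,6,9a-trimethyl-2-{[(triisopropylsilyl)oxy]methyl}-2,5,5a,6,7,8,9,9a-octahydro-1-benzoxepine | BrC1=CC[C@H]2C(C)(C)[C@@H](Br)CC[C@]2(C)O[C@@]1(OC)CO[Si](C(C)C)(C(C)C)C(C)C | intermediate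
14 | (2S,5aS,7S,9aS)-3,7-dibromo-6,6,9a-trimethyl-2-{[(triisopropylsilyl)oxy]methyl}-2,5,5a,6,7,8,9,9a-octahydro-1-benzoxepine | BrC1=CC[C@H]2C(C)(C)[C@@H](Br)CC[C@]2(C)O[C@H]1CO[Si](C(C)C)(C(C)C)C(C)C | intermediate
15 | (2R,5aS,7S,9aS)-7-bromo-3,6,6,9a-tetramethyl-2-{[(triisopropylsilyl)oxy]methyl}-2,5,5a,6,7,8,9,9a-octahydro-1-benzoxepine | CC1=CC[C@H]2C(C)(C)[C@@H](Br)CC[C@]2(C)O[C@H]1CO[Si](C(C)C)(C(C)C)C(C)C | intermediate
16 | [(2R,5aS,7S,9aS)-7-bromo-3,6,6,9a-tetramethyl-2,5,5a,6,7,8,9,9a-octahydro-1-benzoxepin-2-yl]methanol | CC1=CC[C@H]2C(C)(C)[C@@H](Br)CC[C@]2(C)O[C@H]1CO | intermediate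
17 | (2R,5aS,7S,9aS)-7-bromo-2-(bromomethyl)-3,6,6,9a-tetramethyl-2,5,5a,6,7,8,9,9a-octahydro-1-benzoxepine | CC1=CC[C@H]2C(C)(C)[C@@H](Br)CC[C@]2(C)O[C@H]1CBr | intermediate
18 | (2R,3R,4R,5aS,7S,9aS)-7-bromo-2-(bromomethyl)-3,4-epoxy-3,6,6,9a-tetramethyldecahydro-1-benzoxepine | C[C@@]12O[C@@H]1C[C@H]3C(C)(C)[C@@H](Br)CC[C@]3(C)O[C@H]2CBr | intermediate
19 | (2R,4R,5aS,7S,9aS)-7-bromo-2-(bromomethyl)-6,6,9a-trimethyl-3-methylidenedecahydro-1-benzoxepin-4-ol | C=C1[C@H](O)C[C@H]2C(C)(C)[C@@H](Br)CC[C@]2(C)O[C@H]1CBr | target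

**Step count**

Total: 15 steps. Longest linear sequence: 15 steps (from geranyl bromide).

**Steps most likely to fail**

Step 9 (key step). The cation may lose a C12 proton instead of taking up methanol, giving a cross-conjugated bromo dienol ether. The very labile 2-alkyl-2-alkoxy cyclopropane may also ionize already during carbene addition and be lost to adventitious hydrolysis, or the silyl ether may be cleaved on prolonged heating. Silver promotion at room temperature is only a change of conditions; the fallback inserts C1 in another way and sets out from 10. Ozonolysis of the enol ether (O3, pyridine, CH2Cl2, −78 °C; PPh3) cuts C11=C2 to give (1S,2S,4S)-4-bromo-1,3,3-trimethyl-2-(2-oxoethyl)cyclohexyl [(triisopropylsilyl)oxy]acetate F1. Stork–Zhao-type olefination with the α-iodoethylidene ylide (Ph3P(CHICH3)I, NaHMDS, THF, −78 °C) should convert the aldehyde into the (Z)-vinyl iodide F2, which already carries C1 and its methyl. Iodine–lithium exchange (t-BuLi, Et2O, −100 °C) and intramolecular acylation of the vinyllithium by the glycolate ester then give the (Z)-hydroxy enone F3, in equilibrium with its seven-membered hemiketal. Reductive etherification (Et3SiH, TMSOTf, CH2Cl2, −78 °C) passes through the same type of oxocarbenium ion as step 10 and returns to the route at 15, so that steps 8–11 are bypassed.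

Step 3. Enantiocontrol may erode through uncatalysed Br+ transfer or through binding of the free acid to the Lewis-base catalyst, and direct bromolactonization at the proximal C4=C9 alkene may compete. The fallback sets out from 5 and gives up asymmetric induction. Racemic bromocyclization with bromodiethylsulfonium bromopentachloroantimonate (MeNO2, −25 °C) gives the trans-fused lactone as a racemate, that is 6 together with its enantiomer, the (4aR,6R,8aR)-lactone F4. Preparative chromatography on a chiral stationary phase separates the two, F4 is discarded and the route is rejoined at 6.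

Step 14. Facial selectivity may be poor or reversed, because the oxepene is conformationally mobile and the β face is screened only by the C11 CH2Br group. The fallback sets out from 17 and corrects the carbinol centre afterwards. If the β-epoxide F5 predominates, it is taken through the aluminium amide isomerization of step 15 to the C2-epimeric allylic alcohol F6. Mitsunobu inversion (4-nitrobenzoic acid, DIAD, PPh3, THF, 0 °C) gives the 4-nitrobenzoate F7 with the α-oxygen at C2, and methanolysis (K2CO3, MeOH, rt) returns to the route at 19.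

**Further compounds**

F1 | step 9 | (1S,2S,4S)-4-bromo-1,3,3-trimethyl-2-(2-oxoethyl)cyclohexyl [(triisopropylsilyl)oxy]acetate | O=CC[C@H]1C(C)(C)[C@@H](Br)CC[C@]1(C)OC(=O)CO[Si](C(C)C)(C(C)C)C(C)C
F2 | step 9 | (1S,2S,4S)-4-bromo-2-[(2Z)-3-iodobut-2-en-1-yl]-1,3,3-trimethylcyclohexyl [(triisopropylsilyl)oxy]acetate | C/C(I)=C/C[C@H]1C(C)(C)[C@@H](Br)CC[C@]1(C)OC(=O)CO[Si](C(C)C)(C(C)C)C(C)C
F3 | step 9 | (3Z)-5-[(1S,3S,6S)-3-bromo-6-hydroxy-2,2,6-trimethylcyclohexyl]-3-methyl-1-[(triisopropylsilyl)oxy]pent-3-en-2-one | C/C(=C/C[C@H]1C(C)(C)[C@@H](Br)CC[C@]1(C)O)C(=O)CO[Si](C(C)C)(C(C)C)C(C)C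
F4 | step 3 | (4aR,6R,8aR)-6-bromo-5,5,8a-trimethyloctahydro-2H-chromen-2-one (enantiomer of 6) | O=C1CC[C@@H]2C(C)(C)[C@H](Br)CC[C@@]2(C)O1
F5 | step 14 | (2R,3S,4S,5aS,7S,9aS)-7-bromo-2-(bromomethyl)-3,4-epoxy-3,6,6,9a-tetramethyldecahydro-1-benzoxepine (β-epoxide) | C[C@]12O[C@H]1C[C@H]3C(C)(C)[C@@H](Br)CC[C@]3(C)O[C@H]2CBr
F6 | step 14 | (2R,4S,5aS,7S,9aS)-7-bromo-2-(bromomethyl)-6,6,9a-trimethyl-3-methylidenedecahydro-1-benzoxepin-4-ol (C2 epimer of 19) | C=C1[C@@H](O)C[C@H]2C(C)(C)[C@@H](Br)CC[C@]2(C)O[C@H]1CBr
F7 | step 14 | (2R,4R,5aS,7S,9aS)-7-bromo-2-(bromomethyl)-6,6,9a-trimethyl-3-methylidenedecahydro-1-benzoxepin-4-yl 4-nitrobenzoate | C=C1[C@H](OC(=O)c3ccc(cc3)[N+](=O)[O-])C[C@H]2C(C)(C)[C@@H](Br)CC[C@]2(C)O[C@H]1CBr
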